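Everything rests on cutting ring C at C3–C4. C4 is the aryl ketone carbon on ring A and C3 the methylene beside the C2 ether, so C4 is carried as a 1,3-dithiane and used as an acyl anion that alkylates C3, while C2 is set beforehand as the aryl ether of a chlorohydrin. In one operation the lithiated dithiane displaces the primary chloride (6-exo-tet), forming C3–C4 and the pyranone ring as its C4 dithioketal; with no C4 carbonyl there is no C3 enolate, so O1 cannot be expelled and C2 is safe. The precursor is the tribenzylated 2-aryl-1,3-dithiane bearing the (S)-N-methylpiperidine at C6 and the (R)-ArO–CH(Ar′)–CH2Cl ether at C8a.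

Key step: step 12

Remarks on the chemistry:
(a) The target is taken as the free base, (S) at piperidine C2 and (S) at flavanone C2, as the SMILES encodes; the structures were checked and no correction was needed.
(b) The future C2 reads R in 18 and S in 20–22 for the same spatial arrangement, because CH2Cl outranks aryl whereas the ring CH2 does not.
(c) Metalation is planned with n-BuLi, because lithium amides remove sulfur-stabilised C–H bonds slowly and this dithiane is crowded and electron-rich.
(d) The dithioketal is opened with HgCl2, a weak electrophile towards the activated C8–H.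
(e) Ring B enters as the preformed benzyl ether 15, because a phenolic phenacyl chloride would alkylate itself under basic benzylation.
(f) N-Methylation is done on the sulfinamide, so that formaldehyde never meets the free, Mannich-reactive phenol.

Step 1
Reactants: 1 2,4,6-trihydroxybenzaldehyde
Product: 2 2,6-dihydroxy-4-(methoxymethoxy)benzaldehyde
Conditions: MOMCl (1.0 equiv), i-Pr2NEt (1.1 equiv), THF, −10 → 0 °C
Reagents that add atoms: chloromethyl methyl ether, COCCl
Why: Williamson-type O-alkylation: the para hydroxyl is the most acidic and the only one not engaged in a hydrogen bond to the formyl oxygen, so one equivalent of MOMCl with a hindered amine base should etherify it in preference to the ortho hydroxyls.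

Step 2
Reactants: 2 2,6-dihydroxy-4-(methoxymethoxy)benzaldehyde
Product: 3 2,6-bis(benzyloxy)-4-(methoxymethoxy)benzaldehyde
Conditions: BnBr (2.4 equiv), K2CO3, DMF, 60 °C
Reagents that add atoms: benzyl bromide, BrCc1ccccc1
Why: Williamson ether synthesis: once the para oxygen is capped, K2CO3 in warm DMF should benzylate both chelated ortho hydroxyls, the MOM acetal being inert to base.

Step 3
Reactants: 3 2,6-bis(benzyloxy)-4-(methoxymethoxy)benzaldehyde; 4 (R)-2-methylpropane-2-sulfinamide
Product: 5 (R)-N-{(E)-[2,6-bis(benzyloxy)-4-(methoxymethoxy)phenyl]methylidene}-2-methylpropane-2-sulfinamide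
Conditions: Ti(OEt)4 (2 equiv), THF, 65 °C
Reagents that add atoms: none
Why: Sulfinimine condensation: Ti(OEt)4 activates the hindered, electron-rich aldehyde and traps the water formed, which should give the E aldimine without touching the sulfur stereocentre.

Step 4
Reactants: 5 (R)-N-{(E)-[2,6-bis(benzyloxy)-4-(methoxymethoxy)phenyl]methylidene}-2-methylpropane-2-sulfinamide; 6 1-bromo-4-chlorobutane
Product: 8 (R)-N-{(1S)-1-[2,6-bis(benzyloxy)-4-(methoxymethoxy)phenyl]-5-chloropentyl}-2-methylpropane-2-sulfinamide, via 4-chlorobutylmagnesium bromide 7 (not isolated)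
Conditions: 6, Mg, Et2O, rt; then 5, CH2Cl2, −48 °C → rt; aq. NH4Cl
Reagents that add atoms: none
Why: Diastereoselective Grignard addition to an N-tert-butanesulfinyl aldimine: magnesium inserts into the C–Br bond only, and in CH2Cl2 the alkyl group is delivered through a six-membered chair transition state with magnesium on the sulfinyl oxygen and tert-butyl equatorial, so that the (R)-sulfinyl group should set the (S) carbon that becomes piperidine C2.

Step 5
Reactants: 8 (R)-N-{(1S)-1-[2,6-bis(benzyloxy)-4-(methoxymethoxy)phenyl]-5-chloropentyl}-2-methylpropane-2-sulfinamide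
Product: 9 (R)-N-{(1S)-1-[2,6-bis(benzyloxy)-4-(methoxymethoxy)phenyl]-5-chloropentyl}-N,2-dimethylpropane-2-sulfinamide
Conditions: LiN(SiMe3)2 (1.2 equiv), THF, −78 °C; MeI (3 equiv), −78 → 0 °C
Reagents that add atoms: iodomethane, CI
Why: N-alkylation of a sulfinamide anion: at low temperature the lithium sulfinamide should be methylated by MeI faster than it closes onto the primary chloride, and the adjacent stereocentre bears no acidic hydrogen.

Step 6
Reactants: 9 (R)-N-{(1S)-1-[2,6-bis(benzyloxy)-4-(methoxymethoxy)phenyl]-5-chloropentyl}-N,2-dimethylpropane-2-sulfinamide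
Product: 11 3,5-bis(benzyloxy)-4-[(2S)-1-methylpiperidin-2-yl]phenol, via amino chloride hydrochloride 10 (not isolated)
Conditions: HCl (3 M in MeOH), rt; evaporate; NaHCO3, NaI (cat.), MeCN/H2O, 50 °C
Reagents that add atoms: none
Why: Acid methanolysis followed by intramolecular SN2 N-alkylation: HCl in MeOH cleaves the N–S bond and the MOM acetal at room temperature, and after neutralisation the secondary amine should close the piperidine ring in a 6-exo-tet displacement of chloride that does not involve the stereocentre.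

Step 7
Reactants: 11 3,5-bis(benzyloxy)-4-[(2S)-1-methylpiperidin-2-yl]phenol
Product: 12 2,4-bis(benzyloxy)-6-hydroxy-3-[(2S)-1-methylpiperidin-2-yl]benzaldehyde
Conditions: MgCl2, Et3N, (CH2O)n, THF, 65 °C
Reagents that add atoms: paraformaldehyde (as formaldehyde), C=O
Why: Casnati–Skattebøl ortho-formylation: the magnesium phenoxide directs formaldehyde to the ortho carbon and a second formaldehyde oxidises the hydroxymethyl intermediate, and because the two ortho positions are equivalent by symmetry a single salicylaldehyde should result.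

Step 8
Reactants: 12 2,4-bis(benzyloxy)-6-hydroxy-3-[(2S)-1-methylpiperidin-2-yl]benzaldehyde; 13 propane-1,3-dithiol
Product: 14 3,5-bis(benzyloxy)-2-(1,3-dithian-2-yl)-4-[(2S)-1-methylpiperidin-2-yl]phenol
Conditions: BF3·OEt2 (2.5 equiv), CH2Cl2, 0 °C
Reagents that add atoms: none
Why: Lewis acid dithioacetalisation: BF3 activates the chelated aldehyde for double thiol addition, the excess compensating for BF3 held by the amine, and the benzyl ethers should survive the short exposure at 0 °C.

Step 9
Reactants: 15 1-[4-(benzyloxy)phenyl]ethan-1-one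
Product: 16 1-[4-(benzyloxy)phenyl]-2-chloroethan-1-one
Conditions: SO2Cl2 (1.1 equiv), MeOH (2 equiv), CH2Cl2, 0 °C → rt
Reagents that add atoms: sulfuryl chloride, O=S(=O)(Cl)Cl
Why: Electrophilic α-chlorination of the ketone enol with SO2Cl2, moderated by MeOH so that it should stop at the monochloride, the acyl group shielding the ring from chlorination.

Step 10
Reactants: 16 1-[4-(benzyloxy)phenyl]-2-chloroethan-1-one
Product: 17 (1S)-1-[4-(benzyloxy)phenyl]-2-chloroethan-1-ol
Conditions: BH3·SMe2 (0.7 equiv), (S)-Me-CBS [(3aS)-1-methyl-3,3-diphenyltetrahydro-1H,3H-pyrrolo[1,2-c][1,3,2]oxazaborole, 10 mol %], THF, 0 °C; then H2O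
Reagents that add atoms: none
Why: Corey–Bakshi–Shibata reduction: the (S)-oxazaborolidine binds the ketone with aryl as the large group and borane delivers hydride to one face, which should give the (S)-chlorohydrin (the spatial sense of (R)-1-phenylethanol, the descriptor following from CH2Cl outranking aryl).

Step 11
Reactants: 14 3,5-bis(benzyloxy)-2-(1,3-dithian-2-yl)-4-[(2S)-1-methylpiperidin-2-yl]phenol; 17 (1S)-1-[4-(benzyloxy)phenyl]-2-chloroethan-1-ol
Product: 18 (2S)-2-{2,6-bis(benzyloxy)-4-[(1R)-1-[4-(benzyloxy)phenyl]-2-chloroethoxy]-3-(1,3-dithian-2-yl)phenyl}-1-methylpiperidine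
Conditions: PPh3, DIAD, toluene, 0 °C → rt
Reagents that add atoms: none
Why: Mitsunobu etherification: the phenoxide displaces the alkoxyphosphonium of 17 by SN2 with inversion, so the (S)-alcohol should give the (R)-ether, which is the spatial arrangement of (2S)-C2, while toluene and the electron-withdrawing CH2Cl group disfavour ionisation of the benzylic centre.

Step 12
Reactants: 18 (2S)-2-{2,6-bis(benzyloxy)-4-[(1R)-1-[4-(benzyloxy)phenyl]-2-chloroethoxy]-3-(1,3-dithian-2-yl)phenyl}-1-methylpiperidine
Product: 20 (2S)-5,7-bis(benzyloxy)-2-[4-(benzyloxy)phenyl]-6-[(2S)-1-methylpiperidin-2-yl]spiro[chromane-4,2′-[1,3]dithiane], via 2-lithiodithiane 19 (not isolated)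
Conditions: n-BuLi (1.1 equiv), THF, −78 °C → 0 °C; aq. NH4Cl
Reagents that add atoms: none
Why: n-BuLi removes the dithiane C–H, the only proton flanked by two sulfur atoms, to give the 2-lithio-2-aryl-1,3-dithiane 19, a masked C4 acyl anion, which displaces chloride at C3 by intramolecular SN2 and forms the C3–C4 bond. The closest known reaction type is the Corey–Seebach alkylation in its intramolecular form, the cycloalkylation of 2-(ω-chloroalkyl)-1,3-dithianes with n-BuLi. Ring C closes in the 6-exo-tet mode, with C4 ending as the spiro dithioketal. No stereocentre is created, and C2 is a spectator that keeps its geometry, its descriptor changing from R to S only through the priority change at C3. The step needs chemoselectivity for dithiane metalation over loss of HCl across C2–C3 and over lithiation of C8–H or the OCH2Ph groups: the sulfur-stabilised C–H is by far the most acidic and should react at −78 °C, chloride is a poor partner for elimination and inert to halogen–lithium exchange, and because C4 is not a carbonyl no C3 enolate can expel the O1 phenoxide and scramble C2 through a chalcone.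

Step 13
Reactants: 20 (2S)-5,7-bis(benzyloxy)-2-[4-(benzyloxy)phenyl]-6-[(2S)-1-methylpiperidin-2-yl]spiro[chromane-4,2′-[1,3]dithiane]
Product: 21 (2S)-5,7-bis(benzyloxy)-2-[4-(benzyloxy)phenyl]-6-[(2S)-1-methylpiperidin-2-yl]-2,3-dihydro-4H-chromen-4-one
Conditions: HgCl2 (2.2 equiv), CaCO3, MeCN/H2O (4:1), rt
Reagents that add atoms: water, O
Why: Thiophile-assisted hydrolysis of a dithioketal: HgCl2 binds sulfur, the electron-rich ring A assists C–S ionisation and water delivers the C4 ketone under buffered conditions that generate no C3 enolate, so C2 should be retained, and HgCl2 is preferred to more electrophilic mercury salts because it should not mercurate the activated C8–H.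

Step 14
Reactants: 21 (2S)-5,7-bis(benzyloxy)-2-[4-(benzyloxy)phenyl]-6-[(2S)-1-methylpiperidin-2-yl]-2,3-dihydro-4H-chromen-4-one
Product: 22 (2S)-5,7-dihydroxy-2-(4-hydroxyphenyl)-6-[(2S)-1-methylpiperidin-2-yl]-2,3-dihydro-4H-chromen-4-one
Conditions: H2 (1 atm), 10% Pd/C, EtOAc/MeOH, rt
Reagents that add atoms: none
Why: Catalytic hydrogenolysis of benzyl aryl ethers: at ambient pressure and temperature the three O-benzyl groups should be cleaved while the chelated C4 ketone, the cyclic benzylic C2–O1 ether and the benzylic C–N bond of the piperidine remain, and the neutral medium leaves both stereocentres untouched.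

Compound list
1 | 2,4,6-trihydroxybenzaldehyde | O=Cc1c(O)cc(O)cc1O | starting material
2 | 2,6-dihydroxy-4-(methoxymethoxy)benzaldehyde | COCOc1cc(O)c(C=O)c(O)c1 | intermediate
3 | 2,6-bis(benzyloxy)-4-(methoxymethoxy)benzaldehyde | COCOc1cc(OCc2ccccc2)c(C=O)c(OCc2ccccc2)c1 | intermediate
4 | (R)-2-methylpropane-2-sulfinamide | CC(C)(C)[S@@](=O)N | starting material
5 | (R)-N-{(E)-[2,6-bis(benzyloxy)-4-(methoxymethoxy)phenyl]methylidene}-2-methylpropane-2-sulfinamide | CC(C)(C)[S@@](=O)/N=C/c1c(OCc2ccccc2)cc(OCOC)cc1OCc1ccccc1 | intermediate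
6 | 1-bromo-4-chlorobutane | ClCCCCBr | starting material
7 | 4-chlorobutylmagnesium bromide | ClCCCC[Mg]Br | intermediate
8 | (R)-N-{(1S)-1-[2,6-bis(benzyloxy)-4-(methoxymethoxy)phenyl]-5-chloropentyl}-2-methylpropane-2-sulfinamide | CC(C)(C)[S@@](=O)N[C@@H](CCCCCl)c1c(OCc2ccccc2)cc(OCOC)cc1OCc1ccccc1 | intermediate
9 | (R)-N-{(1S)-1-[2,6-bis(benzyloxy)-4-(methoxymethoxy)phenyl]-5-chloropentyl}-N,2-dimethylpropane-2-sulfinamide | CC(C)(C)[S@@](=O)N(C)[C@@H](CCCCCl)c1c(OCc2ccccc2)cc(OCOC)cc1OCc1ccccc1 | intermediate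
10 | 3,5-bis(benzyloxy)-4-[(1S)-5-chloro-1-(methylamino)pentyl]phenol hydrochloride | CN[C@@H](CCCCCl)c1c(OCc2ccccc2)cc(O)cc1OCc1ccccc1.Cl | intermediate
11 | 3,5-bis(benzyloxy)-4-[(2S)-1-methylpiperidin-2-yl]phenol | CN1CCCC[C@H]1c1c(OCc2ccccc2)cc(O)cc1OCc1ccccc1 | intermediate
12 | 2,4-bis(benzyloxy)-6-hydroxy-3-[(2S)-1-methylpiperidin-2-yl]benzaldehyde | CN1CCCC[C@H]1c1c(OCc2ccccc2)cc(O)c(C=O)c1OCc1ccccc1 | intermediate
13 | propane-1,3-dithiol | SCCCS | starting material
14 | 3,5-bis(benzyloxy)-2-(1,3-dithian-2-yl)-4-[(2S)-1-methylpiperidin-2-yl]phenol | CN1CCCC[C@H]1c1c(OCc2ccccc2)cc(O)c(C2SCCCS2)c1OCc1ccccc1 | intermediate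
15 | 1-[4-(benzyloxy)phenyl]ethan-1-one | CC(=O)c1ccc(OCc2ccccc2)cc1 | starting material
16 | 1-[4-(benzyloxy)phenyl]-2-chloroethan-1-one | O=C(CCl)c1ccc(OCc2ccccc2)cc1 | intermediate
17 | (1S)-1-[4-(benzyloxy)phenyl]-2-chloroethan-1-ol | O[C@H](CCl)c1ccc(OCc2ccccc2)cc1 | intermediate
18 | (2S)-2-{2,6-bis(benzyloxy)-4-[(1R)-1-[4-(benzyloxy)phenyl]-2-chloroethoxy]-3-(1,3-dithian-2-yl)phenyl}-1-methylpiperidine | CN1CCCC[C@H]1c1c(OCc2ccccc2)cc(O[C@@H](CCl)c2ccc(OCc3ccccc3)cc2)c(C2SCCCS2)c1OCc1ccccc1 | intermediate
19 | (2S)-2-{2,6-bis(benzyloxy)-4-[(1R)-1-[4-(benzyloxy)phenyl]-2-chloroethoxy]-3-(2-lithio-1,3-dithian-2-yl)phenyl}-1-methylpiperidine | CN1CCCC[C@H]1c1c(OCc2ccccc2)cc(O[C@@H](CCl)c2ccc(OCc3ccccc3)cc2)c(C2([Li])SCCCS2)c1OCc1ccccc1 | intermediate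
20 | (2S)-5,7-bis(benzyloxy)-2-[4-(benzyloxy)phenyl]-6-[(2S)-1-methylpiperidin-2-yl]spiro[chromane-4,2′-[1,3]dithiane] | CN1CCCC[C@H]1c1c(OCc2ccccc2)cc2c(c1OCc1ccccc1)C1(SCCCS1)C[C@@H](c1ccc(OCc3ccccc3)cc1)O2 | intermediate
21 | (2S)-5,7-bis(benzyloxy)-2-[4-(benzyloxy)phenyl]-6-[(2S)-1-methylpiperidin-2-yl]-2,3-dihydro-4H-chromen-4-one | CN1CCCC[C@H]1c1c(OCc2ccccc2)cc2c(c1OCc1ccccc1)C(=O)C[C@@H](c1ccc(OCc3ccccc3)cc1)O2 | intermediate
22 | (2S)-5,7-dihydroxy-2-(4-hydroxyphenyl)-6-[(2S)-1-methylpiperidin-2-yl]-2,3-dihydro-4H-chromen-4-one (CNP0146489.1) | CN1CCCC[C@H]1c1c(O)cc2c(c1O)C(=O)C[C@@H](c1ccc(O)cc1)O2 | target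

Total step count: 14. Longest linear sequence: 12 steps (steps 1–8, then 11–14); steps 9–10 form the side branch to 17.

Steps most likely to fail

Step 12. Metalation of the crowded, electron-rich aryl dithiane may lag, so that base-induced loss of HCl across C2–C3 or lithiation elsewhere competes with ring closure. The fallback closes ring C by the classical chalcone route and sets out from aldehyde 12. MeMgBr (excess, THF, 0 °C) should give 1-{2,4-bis(benzyloxy)-6-hydroxy-3-[(2S)-1-methylpiperidin-2-yl]phenyl}ethan-1-ol F1. MnO2 (CH2Cl2) should oxidise it to the corresponding 2′-hydroxyacetophenone F2. Claisen–Schmidt condensation with commercial 4-(benzyloxy)benzaldehyde (KOH, EtOH) should give the 2′-hydroxychalcone F3. NaOAc in EtOH at reflux should then close ring C by oxa-Michael addition, giving 21 together with its (2R)-epimer F4. The two are diastereomers because of the fixed piperidine centre and should be separable by chromatography; F4 can be re-equilibrated through F3 under the same conditions. The route is rejoined at 21.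

Step 11. Ionisation of the activated benzylic alkoxyphosphonium would erode configuration at the future C2, and coupling of the hindered phenol may be slow. The fallback gives up stereospecific etherification for a plain SN2 alkylation and diastereomer separation, and sets out from phenol 14. It would be O-alkylated (K2CO3, DMF, rt) with racemic methyl bromo[4-(benzyloxy)phenyl]acetate F5, which is made from commercial [4-(benzyloxy)phenyl]acetic acid by Hell–Volhard–Zelinsky bromination and methanol quench. This should give the methyl 2-aryloxy-2-arylacetate F6 as both epimers at the new centre. LiBH4 (THF) should reduce it to the 2-aryloxy-2-arylethanol F7. An Appel reaction (PPh3, CCl4) should then give 18 together with its (1S)-epimer F8, separable by chromatography. The route is rejoined at 18.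

Step 4. Facial selectivity may be eroded or reversed if the ortho benzyloxy groups compete with the sulfinyl oxygen for magnesium, and addition to the crowded aldimine may be sluggish. The fallback sets the centre by hydride delivery to a ketimine through an open transition state and sets out from aldehyde 3. Grignard reagent 7 should add to 3 to give racemic 1-[2,6-bis(benzyloxy)-4-(methoxymethoxy)phenyl]-5-chloropentan-1-ol F9. Dess–Martin periodinane should oxidise it to the aryl ketone F10. Condensation with 4 (Ti(OEt)4, THF, 70 °C) should give the (R)-N-sulfinyl ketimine F11. Reduction with LiBH(s-Bu)3 (THF, −78 °C) should then give sulfinamide 8. The route is rejoined at 8.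

Further compounds
F1 | step 12 | 1-{2,4-bis(benzyloxy)-6-hydroxy-3-[(2S)-1-methylpiperidin-2-yl]phenyl}ethan-1-ol (both carbinol epimers) | CN1CCCC[C@H]1c1c(OCc2ccccc2)cc(O)c(C(C)O)c1OCc1ccccc1
F2 | step 12 | 1-{2,4-bis(benzyloxy)-6-hydroxy-3-[(2S)-1-methylpiperidin-2-yl]phenyl}ethan-1-one | CN1CCCC[C@H]1c1c(OCc2ccccc2)cc(O)c(C(C)=O)c1OCc1ccccc1
F3 | step 12 | (2E)-1-{2,4-bis(benzyloxy)-6-hydroxy-3-[(2S)-1-methylpiperidin-2-yl]phenyl}-3-[4-(benzyloxy)phenyl]prop-2-en-1-one | CN1CCCC[C@H]1c1c(OCc2ccccc2)cc(O)c(C(=O)/C=C/c2ccc(OCc3ccccc3)cc2)c1OCc1ccccc1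
F4 | step 12 | (2R)-5,7-bis(benzyloxy)-2-[4-(benzyloxy)phenyl]-6-[(2S)-1-methylpiperidin-2-yl]-2,3-dihydro-4H-chromen-4-one | CN1CCCC[C@H]1c1c(OCc2ccccc2)cc2c(c1OCc1ccccc1)C(=O)C[C@H](c1ccc(OCc3ccccc3)cc1)O2
F5 | step 11 | methyl bromo[4-(benzyloxy)phenyl]acetate (racemic) | COC(=O)C(Br)c1ccc(OCc2ccccc2)cc1
F6 | step 11 | methyl {3,5-bis(benzyloxy)-2-(1,3-dithian-2-yl)-4-[(2S)-1-methylpiperidin-2-yl]phenoxy}[4-(benzyloxy)phenyl]acetate (both epimers at the new centre) | CN1CCCC[C@H]1c1c(OCc2ccccc2)cc(OC(C(=O)OC)c2ccc(OCc3ccccc3)cc2)c(C2SCCCS2)c1OCc1ccccc1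
F7 | step 11 | 2-{3,5-bis(benzyloxy)-2-(1,3-dithian-2-yl)-4-[(2S)-1-methylpiperidin-2-yl]phenoxy}-2-[4-(benzyloxy)phenyl]ethan-1-ol (both epimers at the new centre) | CN1CCCC[C@H]1c1c(OCc2ccccc2)cc(OC(CO)c2ccc(OCc3ccccc3)cc2)c(C2SCCCS2)c1OCc1ccccc1
F8 | step 11 | (2S)-2-{2,6-bis(benzyloxy)-4-[(1S)-1-[4-(benzyloxy)phenyl]-2-chloroethoxy]-3-(1,3-dithian-2-yl)phenyl}-1-methylpiperidine | CN1CCCC[C@H]1c1c(OCc2ccccc2)cc(O[C@H](CCl)c2ccc(OCc3ccccc3)cc2)c(C2SCCCS2)c1OCc1ccccc1
F9 | step 4 | 1-[2,6-bis(benzyloxy)-4-(methoxymethoxy)phenyl]-5-chloropentan-1-ol (racemic) | OC(CCCCCl)c1c(OCc2ccccc2)cc(OCOC)cc1OCc1ccccc1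
F10 | step 4 | 1-[2,6-bis(benzyloxy)-4-(methoxymethoxy)phenyl]-5-chloropentan-1-one | O=C(CCCCCl)c1c(OCc2ccccc2)cc(OCOC)cc1OCc1ccccc1
F11 | step 4 | (R)-N-{(1E)-1-[2,6-bis(benzyloxy)-4-(methoxymethoxy)phenyl]-5-chloropentylidene}-2-methylpropane-2-sulfinamide | CC(C)(C)[S@@](=O)/N=C(\CCCCCl)c1c(OCc2ccccc2)cc(OCOC)cc1OCc1ccccc1
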